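A direct plan would mono-methylate 2',4',6'-trihydroxyacetophenone to its 4'-methyl ether A1, mask one ortho hydroxyl as a benzyl ether,
condense with 4-(benzyloxy)benzaldehyde to chalcone A2, close ring C with alkaline hydrogen peroxide to flavonol A3, methylate the 3-OH,
hydrogenolyse both benzyl ethers to diphenol A4 and prenylate the 4'-OH last.
Its weakest steps would be: (a) the oxidative ring closure of A2, because a 6'-alkoxy-2'-hydroxychalcone can close 5-exo to an aurone
as well as 6-endo to the flavonol, so that the size of ring C would be left to chance;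
(b) the benzylation and the hydrogenolysis, two steps that add nothing to the skeleton and force the hydrogenation-sensitive prenyl group to the very end;
(c) the final prenylation of A4, which would demand 4'-O against 5-O and O against C selectivity on the most precious material,
after an opening mono-methylation that must pick one hydroxyl out of three.

**Plan of the new route**
The retrosynthesis cuts ring A, not ring C: C4a–C5, C5–C6, C7–C8 and C8–C8a are made together in the last step from a 2-(diazoacetyl)-4-pyranone and methoxyacetylene; C2–C1' is cut before that (cross-coupling).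
Ring C is bought as comenic acid, ring B is joined to it, and ring A arises last.
The feature that allows this is ring A itself: free OH at C5 peri to the C4 carbonyl, OMe at C7, H at C6 and C8, i.e. the 1-hydroxy-3-alkoxy arene
that a ketene/alkoxyalkyne benzannulation delivers (ketene C=O becomes C5–OH, the alkyne carbons become C6–H and C7–OMe).
Ring C is never closed, no protecting group is used and no hydroxyl has to be chosen among others: the 3-OMe comes from the only OH of comenic acid,
the 7-OMe from the alkyne, the 5-OH is born free, and the prenyl ether enters with ring B before the core exists.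

Key step: step 7

Assumption: methoxyacetylene is volatile and not reliably stocked, so it is made fresh (step 6); comenic acid, the pinacol ester of 4-hydroxyphenylboronic acid and chloroacetaldehyde dimethyl acetal are bought.

Step 1
Reactants: 1 5-hydroxy-4-oxo-4H-pyran-2-carboxylic acid (comenic acid)
Product: 2 6-bromo-5-hydroxy-4-oxo-4H-pyran-2-carboxylic acid
Conditions: Br2 (1.0 equiv), H2O, 20 °C; product filtered
Reagents that add atoms: bromine BrBr
Why: Electrophilic bromination of the enol C5(OH)=C6 should be regiospecific, since C6 is the only ring carbon activated by the 5-OH while C3 lies between the C4 carbonyl and the carboxyl-bearing C2.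

Step 2
Reactants: 2 6-bromo-5-hydroxy-4-oxo-4H-pyran-2-carboxylic acid
Product: 3 methyl 6-bromo-5-methoxy-4-oxo-4H-pyran-2-carboxylate
Conditions: MeI (3 equiv), K2CO3 (2.5 equiv), DMF, 20 °C
Reagents that add atoms: iodomethane CI
Why: Williamson O-methylation of the single enolic hydroxyl and SN2 esterification of the carboxylate occur in one operation, and with no second hydroxyl present no selectivity is asked for.

Step 3
Reactants: 4 4-(4,4,5,5-tetramethyl-1,3,2-dioxaborolan-2-yl)phenol
Product: 5 4,4,5,5-tetramethyl-2-{4-[(3-methylbut-2-en-1-yl)oxy]phenyl}-1,3,2-dioxaborolane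
Conditions: prenyl bromide (1.1 equiv), K2CO3 (1.5 equiv), acetone, 50 °C
Reagents that add atoms: 1-bromo-3-methylbut-2-ene CC(C)=CCBr
Why: Williamson (SN2) O-prenylation of the only phenol, with the pinacol boronate stable to K2CO3 in dry acetone, puts the prenyl ether in place before any part of the core is assembled.

Step 4
Reactants: 3 methyl 6-bromo-5-methoxy-4-oxo-4H-pyran-2-carboxylate; 5 4,4,5,5-tetramethyl-2-{4-[(3-methylbut-2-en-1-yl)oxy]phenyl}-1,3,2-dioxaborolane
Product: 7 5-methoxy-6-{4-[(3-methylbut-2-en-1-yl)oxy]phenyl}-4-oxo-4H-pyran-2-carboxylic acid, via methyl ester 6 (not isolated)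
Conditions: PdCl2(dppf) (3 mol %), K3PO4 (2 equiv), 1,4-dioxane/H2O 9:1, 70 °C; then LiOH·H2O (1.5 equiv), THF/H2O, 0 °C; then cold 1 M HCl to pH 3
Reagents that add atoms: lithium hydroxide [Li+].[OH-]
Why: Suzuki–Miyaura coupling at the C6–Br bond of 3 (a vinylogous acyl bromide, hence fast oxidative addition) makes the future C2–C1' bond, and the activated ester is then saponified in the same flask by cold LiOH, to which the aryl prenyl ether and the methyl ether are inert.

Step 5
Reactants: 7 5-methoxy-6-{4-[(3-methylbut-2-en-1-yl)oxy]phenyl}-4-oxo-4H-pyran-2-carboxylic acid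
Product: 9 2-(2-diazoacetyl)-5-methoxy-6-{4-[(3-methylbut-2-en-1-yl)oxy]phenyl}-4H-pyran-4-one, via mixed anhydride 8 (not isolated)
Conditions: iBuOCOCl (1.05 equiv), N-methylmorpholine (1.1 equiv), THF, −20 °C; then CH2N2 (2.5 equiv, Et2O), −20 to 0 °C
Reagents that add atoms: diazomethane C=[N+]=[N-]
Why: Acylation of diazomethane as in the first stage of an Arndt–Eistert sequence; the mixed carbonic anhydride avoids the HCl that would endanger the prenyl ether, diazomethane attacks the more electrophilic pyranoyl carbonyl, and the departing isobutyl carbonate removes the proton to give the diazo ketone.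

Step 6
Reactants: 10 2-chloro-1,1-dimethoxyethane (chloroacetaldehyde dimethyl acetal)
Product: 12 methoxyacetylene (methoxyethyne), via sodium methoxyacetylide 11 (not isolated)
Conditions: NaNH2 (3.1 equiv), liq. NH3, −35 °C; NH3 evaporated; satd aq NaCl, −60 to 25 °C, distilled into a −78 °C trap and used at once as a cold solution in ClCH2CH2Cl
Reagents that add atoms: none
Why: Double β-elimination with sodium amide (loss of methanol, then of HCl) is the classical route from chloroacetaldehyde acetals to alkoxyacetylenes, the product being held as its sodium acetylide until the aqueous quench.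

Step 7
Reactants: 9 2-(2-diazoacetyl)-5-methoxy-6-{4-[(3-methylbut-2-en-1-yl)oxy]phenyl}-4H-pyran-4-one; 12 methoxyacetylene
Product: 17 5-hydroxy-3,7-dimethoxy-2-{4-[(3-methylbut-2-en-1-yl)oxy]phenyl}-4H-chromen-4-one (target), via pyranonylketene 13 (not isolated), via cyclobutenone 14 (not isolated), via dienylketene 15 (not isolated), via dienone tautomer 16 (not isolated)
Conditions: 12 (4 equiv), ClCH2CH2Cl, hν (440–450 nm LEDs), sealed tube, 20 °C; then 80 °C in the dark
Reagents that add atoms: none
Why: Proposed new method: excitation of the long-wavelength band of the diazo carbonyl group should expel N2 with 1,2-shift of the pyranone C2 carbon from the acyl to the diazo carbon (Wolff rearrangement) to give ketene 13; the unsubstituted, nucleophilic carbon of ynol ether 12 attacks the ketene carbonyl carbon, so that [2+2] cycloaddition gives only the 3-methoxycyclobutenone 14, whose reversible conrotatory four-electron opening gives dienylketene 15, and six-electron electrocyclic closure of the ketene carbon onto C3–H of the pyranone followed by enolisation of dienone 16 gives the phenol. The closest known reaction type is the Danheiser benzannulation in its diazo ketone variant, established for aryl and five-membered heteroaryl diazomethyl ketones with alkoxy- and silyloxyalkynes; a 4-pyranon-2-yl group as migrating and ring-closing partner is the untested element, and its C2=C3 bond, less aromatic than a benzene bond, should if anything enter the electrocyclisation more readily. Ring A is closed by a disrotatory six-electron electrocyclisation that can only engage C3, because the other neighbour of C2 is the ring oxygen; the stereocentres of 14 and 16 are transient and none remains. Regioselectivity rests on the polarity match of ketene and ynol ether alone, which places OMe at C7 meta to the new OH at C5 and leaves H at C6 and C8, while the ring-opened ketene of the wrong alkene geometry simply recloses to 14. Chemoselectivity rests on the wavelength (the strong absorptions of the 2-aryl-4-pyranone and of the flavone product lie at shorter wavelength), on the excess of the far more ketenophilic ynol ether over the prenyl alkene, and on the hydrogen bond of the new 5-OH to C4=O, which makes it a poor trap for remaining ketene. Methoxyacetylene has no β-hydrogen on its alkyl group and so cannot fragment by a retro-ene path at 80 °C.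

**Compound list**

1 | 5-hydroxy-4-oxo-4H-pyran-2-carboxylic acid (comenic acid) | OC(=O)c1cc(=O)c(O)co1 | starting material
2 | 6-bromo-5-hydroxy-4-oxo-4H-pyran-2-carboxylic acid | OC(=O)c1cc(=O)c(O)c(Br)o1 | intermediate
3 | methyl 6-bromo-5-methoxy-4-oxo-4H-pyran-2-carboxylate | COC(=O)c1cc(=O)c(OC)c(Br)o1 | intermediate
4 | 4-(4,4,5,5-tetramethyl-1,3,2-dioxaborolan-2-yl)phenol | Oc1ccc(cc1)B1OC(C)(C)C(C)(C)O1 | starting material
5 | 4,4,5,5-tetramethyl-2-{4-[(3-methylbut-2-en-1-yl)oxy]phenyl}-1,3,2-dioxaborolane | CC(C)=CCOc1ccc(cc1)B1OC(C)(C)C(C)(C)O1 | intermediate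
6 | methyl 5-methoxy-6-{4-[(3-methylbut-2-en-1-yl)oxy]phenyl}-4-oxo-4H-pyran-2-carboxylate (not isolated) | COC(=O)c1cc(=O)c(OC)c(-c2ccc(OCC=C(C)C)cc2)o1 | intermediate
7 | 5-methoxy-6-{4-[(3-methylbut-2-en-1-yl)oxy]phenyl}-4-oxo-4H-pyran-2-carboxylic acid | OC(=O)c1cc(=O)c(OC)c(-c2ccc(OCC=C(C)C)cc2)o1 | intermediate
8 | 5-methoxy-6-{4-[(3-methylbut-2-en-1-yl)oxy]phenyl}-4-oxo-4H-pyran-2-carboxylic 2-methylpropyl carbonic anhydride (not isolated) | CC(C)COC(=O)OC(=O)c1cc(=O)c(OC)c(-c2ccc(OCC=C(C)C)cc2)o1 | intermediate
9 | 2-(2-diazoacetyl)-5-methoxy-6-{4-[(3-methylbut-2-en-1-yl)oxy]phenyl}-4H-pyran-4-one | [N-]=[N+]=CC(=O)c1cc(=O)c(OC)c(-c2ccc(OCC=C(C)C)cc2)o1 | intermediate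
10 | 2-chloro-1,1-dimethoxyethane | COC(CCl)OC | starting material
11 | sodium methoxyacetylide (not isolated) | [Na+].[C-]#COC | intermediate
12 | methoxyacetylene | COC#C | intermediate
13 | 5-methoxy-6-{4-[(3-methylbut-2-en-1-yl)oxy]phenyl}-2-(2-oxoethenyl)-4H-pyran-4-one (ketene, not isolated) | O=C=Cc1cc(=O)c(OC)c(-c2ccc(OCC=C(C)C)cc2)o1 | intermediate
14 | racemic 3-methoxy-4-(5-methoxy-6-{4-[(3-methylbut-2-en-1-yl)oxy]phenyl}-4-oxo-4H-pyran-2-yl)cyclobut-2-en-1-one (not isolated) | COC1=CC(=O)C1c1cc(=O)c(OC)c(-c2ccc(OCC=C(C)C)cc2)o1 | intermediate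
15 | (3E)-3-methoxy-4-(5-methoxy-6-{4-[(3-methylbut-2-en-1-yl)oxy]phenyl}-4-oxo-4H-pyran-2-yl)buta-1,3-dien-1-one (dienylketene, pyranonyl cis to the ketene carbon, not isolated) | O=C=C/C(OC)=C\c1cc(=O)c(OC)c(-c2ccc(OCC=C(C)C)cc2)o1 | intermediate
16 | racemic 3,7-dimethoxy-2-{4-[(3-methylbut-2-en-1-yl)oxy]phenyl}-4aH-chromene-4,5-dione (keto tautomer, not isolated) | COC1=CC(=O)C2C(=O)C(OC)=C(c3ccc(OCC=C(C)C)cc3)OC2=C1 | intermediate
17 | 5-hydroxy-3,7-dimethoxy-2-{4-[(3-methylbut-2-en-1-yl)oxy]phenyl}-4H-chromen-4-one | COc1cc(O)c2c(=O)c(OC)c(-c3ccc(OCC=C(C)C)cc3)oc2c1 | target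

**Step count and risks**

Total step count: 7. Longest linear sequence: 5 steps (steps 1, 2, 4, 5, 7).

Steps most likely to fail:

1. Step 7. What may go wrong:
   - light taken up by the aryl-pyranone chromophore instead of the diazo carbonyl;
   - carbene-type reaction of the excited diazo ketone instead of the 1,2-shift;
   - loss of the ketene to dimerisation before the ynol ether captures it.

   Fallback (known chemistry, no light in the bond-forming stages), setting out from 9 and returning at 14: silver-promoted Wolff rearrangement of 9 in aqueous THF (AgO2CPh, Et3N; Arndt–Eistert homologation) would give 2-(5-methoxy-6-{4-[(3-methylbut-2-en-1-yl)oxy]phenyl}-4-oxo-4H-pyran-2-yl)acetic acid F1, kept cold to avoid decarboxylation. 1-Chloro-N,N,2-trimethylprop-1-en-1-amine would convert it under neutral conditions into the acid chloride, 2-(5-methoxy-6-{4-[(3-methylbut-2-en-1-yl)oxy]phenyl}-4-oxo-4H-pyran-2-yl)acetyl chloride F2. Dehydrochlorination of F2 with Et3N in the presence of 12 in the dark would generate ketene 13 and, by the usual ketene/ynol ether [2+2] cycloaddition, cyclobutenone 14. This would be isolated and heated in toluene at 80–110 °C to reach 17 through 15 and 16.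

2. Step 4. What may go wrong:
   - hydrolytic displacement of bromide from the vinylogous acyl bromide by aqueous base;
   - protodeboronation;
   - ionisation of the prenyl ether by the palladium catalyst;
   - opening of the pyranone by hydroxide during saponification.

   Fallback, setting out from 3 and returning at 6: 4-iodophenol would be prenylated (prenyl bromide, K2CO3, acetone) to 1-iodo-4-[(3-methylbut-2-en-1-yl)oxy]benzene F3. Zinc insertion (Zn dust, LiCl, THF, 40 °C) would give {4-[(3-methylbut-2-en-1-yl)oxy]phenyl}zinc iodide F4. Negishi coupling of F4 with 3 (Pd(PPh3)4, THF, 25 °C), base-free and anhydrous, would give ester 6, which would then be saponified separately (LiOH, THF/H2O, 0 °C) to 7.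

3. Step 5. What may go wrong:
   - attack of diazomethane at the carbonate carbonyl, with return of ester;
   - dipolar cycloaddition of diazomethane to the C2=C3 bond of the pyranone.

   Fallback, setting out from 7 and returning at 9: carbonyldiimidazole followed by MeNH(OMe)·HCl would give N,5-dimethoxy-N-methyl-6-{4-[(3-methylbut-2-en-1-yl)oxy]phenyl}-4-oxo-4H-pyran-2-carboxamide F5. MeMgBr (THF, −40 °C) would give the methyl ketone 2-acetyl-5-methoxy-6-{4-[(3-methylbut-2-en-1-yl)oxy]phenyl}-4H-pyran-4-one F6. LiHMDS and CF3CO2CH2CF3 (THF, −78 °C) would give the trifluoroacetylated diketone 4,4,4-trifluoro-1-(5-methoxy-6-{4-[(3-methylbut-2-en-1-yl)oxy]phenyl}-4-oxo-4H-pyran-2-yl)butane-1,3-dione F7, not isolated. MsN3, Et3N and H2O in MeCN would then give diazo ketone 9 by detrifluoroacetylative diazo transfer.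

Further compounds
F1 | step 7 | 2-(5-methoxy-6-{4-[(3-methylbut-2-en-1-yl)oxy]phenyl}-4-oxo-4H-pyran-2-yl)acetic acid | OC(=O)Cc1cc(=O)c(OC)c(-c2ccc(OCC=C(C)C)cc2)o1
F2 | step 7 | 2-(5-methoxy-6-{4-[(3-methylbut-2-en-1-yl)oxy]phenyl}-4-oxo-4H-pyran-2-yl)acetyl chloride | ClC(=O)Cc1cc(=O)c(OC)c(-c2ccc(OCC=C(C)C)cc2)o1
F3 | step 4 | 1-iodo-4-[(3-methylbut-2-en-1-yl)oxy]benzene | CC(C)=CCOc1ccc(I)cc1
F4 | step 4 | {4-[(3-methylbut-2-en-1-yl)oxy]phenyl}zinc iodide | CC(C)=CCOc1ccc([Zn]I)cc1
F5 | step 5 | N,5-dimethoxy-N-methyl-6-{4-[(3-methylbut-2-en-1-yl)oxy]phenyl}-4-oxo-4H-pyran-2-carboxamide | CON(C)C(=O)c1cc(=O)c(OC)c(-c2ccc(OCC=C(C)C)cc2)o1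
F6 | step 5 | 2-acetyl-5-methoxy-6-{4-[(3-methylbut-2-en-1-yl)oxy]phenyl}-4H-pyran-4-one | CC(=O)c1cc(=O)c(OC)c(-c2ccc(OCC=C(C)C)cc2)o1
F7 | step 5 | 4,4,4-trifluoro-1-(5-methoxy-6-{4-[(3-methylbut-2-en-1-yl)oxy]phenyl}-4-oxo-4H-pyran-2-yl)butane-1,3-dione | O=C(CC(=O)C(F)(F)F)c1cc(=O)c(OC)c(-c2ccc(OCC=C(C)C)cc2)o1
A1 | direct plan | 1-(2,6-dihydroxy-4-methoxyphenyl)ethanone | CC(=O)c1c(O)cc(OC)cc1O
A2 | direct plan | (E)-1-[2-(benzyloxy)-6-hydroxy-4-methoxyphenyl]-3-[4-(benzyloxy)phenyl]prop-2-en-1-one | COc1cc(O)c(C(=O)/C=C/c2ccc(OCc3ccccc3)cc2)c(OCc2ccccc2)c1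
A3 | direct plan | 5-(benzyloxy)-2-[4-(benzyloxy)phenyl]-3-hydroxy-7-methoxy-4H-chromen-4-one | COc1cc(OCc2ccccc2)c2c(=O)c(O)c(-c3ccc(OCc4ccccc4)cc3)oc2c1
A4 | direct plan | 5-hydroxy-2-(4-hydroxyphenyl)-3,7-dimethoxy-4H-chromen-4-one | COc1cc(O)c2c(=O)c(OC)c(-c3ccc(O)cc3)oc2c1
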